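# Synthesis plan for CNP0292250.1 (compound 35) by a desymmetrising reductive Heck closure of ring B

## The problem

Compound 35 is a cis-fused decalin (ring A: C1–C5 and C10; ring B: C5–C10) with five stereocentres. Two are quaternary: C4 (methyl and a 3-formyloxy-3-methylbutyl chain) and C10 (methyl). It also carries a secondary alcohol at C3, an exocyclic methylene at C8 and, at C9, a methylene (C11) linked to a 2-methoxy-4-pyranone bearing a methyl ester.

The ring fusion is the stereochemical anchor. H5 and the C10 methyl lie on one face (called α here), which is the convex face of the bicycle. Every other centre shows its small substituent on that face (C4 methyl, H3, H9). C4, C3 and C9 can therefore be controlled from C5/C10, provided that methyl, hydride and hydrogen are each the last group to arrive at their carbon.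

C4, C5 and C10 are contiguous, so forming both quaternary carbons by intermolecular attack on a crowded ring should be avoided. C3 and C8 are both carbonyl-derived and must be distinguishable at every stage, and C9 can epimerise as long as C8 is a ketone.

Three groups will not survive rough treatment. The tertiary formate is lost to bases and nucleophiles. The pyranone (acidic C-methyl, ester, vinylogous carbonate carbon) does not tolerate amide bases. The 1,1-disubstituted alkene does not tolerate acid or radical hydration. They must enter in the order pyranone, alkene, formate, all after the last enolate alkylation.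

The enabling feature is ring A. C1–C5 and C10, with oxygen at C3 para to the methyl-bearing C10, are the skeleton of a 4-alkyl-4-methylcyclohexa-2,5-dienone. This is an achiral compound whose enantiotopic β-carbons become C5 and C1. An arm on C10 (C9–C8–C7=C6) ending in an alkenyl bromide can close ring B onto C5 and create C5 and C10 in one catalytic step.

## Retrosynthesis

**35 back to 32 (end game).** Only heteroatom and methylene bonds are cut. The C3 hydroxyl of 35 is released from silyl ether 34, the formate of 34 is placed on tertiary alcohol 33, and the C8 methylene of 33 comes from ketone 32. The order follows from the labile groups. The formate can go on the tertiary oxygen only while the secondary one is blocked, and it survives acidic but not basic desilylation. The exocyclic alkene must not exist when the side chain is hydrated. The forward steps must be non-basic so that C9 is not epimerised.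

**32 back to 31.** The tertiary alcohol is traced to a prenyl alkene by Markovnikov hydration. Carrying the chain as a prenyl group lets it enter by a fast allylic alkylation and pass through base and hydride steps unprotected. The hydration must then be placed where the prenyl alkene is the only unactivated alkene, which is the case in 31.

**31 back to 21 and 27 (C9–C11).** The bond between C9 and C11 is cut as an aldol condensation of enone 21 with pyranone aldehyde 27, via alkylidene ketone 30. Conjugate reduction of 30 then puts hydrogen on C9. The neighbouring cut, alkylating the C9 enolate with a pyranylmethyl halide, would send the carbon electrophile to the convex face and put C11 on the wrong side. With the condensation route hydrogen arrives last and takes the convex face, as 35 requires. The same reduction removes the C6=C7 bond that served to direct enolisation to C9. The forward reaction needs an enolate that can only form at C9, and an elimination that can only run towards C11 because C10 is quaternary.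

**27 back to 22 and 23 (pyranone).** Aldehyde 27 comes from bromide 26 by formylation. Bromide 26 comes from 4-hydroxy-2-pyranone 25 by O-methylation of the lactone carbonyl, and 25 from 24 by bromination. Pyranone 24 is assembled in one step from methyl acetoacetate 22 and malonyl dichloride 23. All ring atoms and the ester come from two commercial compounds, and the carbon to be functionalised is the most nucleophilic one in 24.

**21 back to 17 (telling C3 and C8 apart).** Enone 21 is unmasked from ketal 20. Before that, C3 is reduced and silylated (19, 20) and the ring A alkene is removed (18) from enone 17. Keeping C8 as a ketal through this stretch is what makes hydride reduction at C3 unambiguous. The alternative, reducing a C3/C8 diketone selectively, has no reliable basis. Hydride has to attack C3 of 18 from the convex face.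

**17 back to 14 and 15 (C4).** Both C4–C bonds are made by alkylating the α′-enolate of enone 14, first with prenyl bromide 15 (giving 16) and then with a methyl electrophile. The order matters: the second group enters on the convex face, so methyl must come second. The enone blocks C2, C10 is quaternary and C8 is a ketal, so C4 is the only acidic position.

**14 back to 13 (key step).** Cutting C5–C6 opens ring B and removes both ring-fusion stereocentres, leading to achiral dienone 13. One ring, one skeletal bond and two stereocentres are formed in the forward step. In 14 the methyl sits on C10, the fusion carbon flanked by C1 and C9, and H sits on C5, flanked by C4 and C6. C8 is carried as a dioxolane, not a ketone, for three reasons. A free ketone would give a product with two enones whose α′-positions (C4, C9) an amide base cannot tell apart. It would make the bromide a vinylogous acyl bromide that can lose its (Z) geometry by bromide addition–elimination. And it would pair an electron-poor alkenylpalladium with an electron-poor alkene.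

**13 back to 7 and 8 (the arm).** The (Z)-bromoalkene of 13 comes from bromoalkyne 12 by cis-hydrogen transfer, and 12 from terminal alkyne 11 by bromination. Ketal 11 comes from ynone 10, and 10 from aldehyde 7 and ethynylmagnesium bromide 8 via alcohol 9. The geometry of the bromide is fixed by a syn addition, and each step has to leave the dienone alone.

**7 back to 1 and 2 (dienone).** Aldehyde 7 is the ozonolysis product of allyl dienone 5. Dienone 5 is the dehydrogenation product of cyclohexenone 4, which is the annulation product of 2-methylpent-4-enal 1 and methyl vinyl ketone 2. The quaternary carbon is made as a racemate and becomes achiral in 5. This route is preferred to a para-C-allylation of a phenol, where O-allylation competes.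

## Roads not taken

**Alternative 1:** C3–C4 and C5–C10 are cut together. On heating, trienoate A1 would undergo an intramolecular Diels–Alder reaction: its (Z)-2-methylenoate (C4, C5) adds across the 1-silyloxy diene (C3, C2, C1, C10) and closes rings A and B at once to octalin A2.
- Merits: both quaternary carbons and four stereocentres are formed in one step, more than the chosen key step delivers.
- Weak points: A1 needs a stereodefined trisubstituted enoate, a substituted silyloxy diene and an enantiopure C9, which is the only source of absolute control and sits on a flexible tether. The cycloaddition joins a fully substituted dienophile carbon to a disubstituted diene terminus, with endo/exo and facial selectivity uncertain. A2 still needs its C4 ester homologated by three carbons and its C11 ether exchanged for the pyranone.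
- Comparison: the chosen plan forms fewer stereocentres in its key step. In return it has a short achiral precursor, absolute control by a catalyst, and a C4 chain that arrives complete.

**Alternative 2:** The cut is C4–C5 with C5 as an arene carbon. A chiral palladium catalyst would couple the C4 enolate of bromoaryl ketone A3 with the aryl bromide, closing ring A as 2-tetralone A4 with the quaternary C4 set.
- Merits: asymmetric α-arylation to quaternary carbons is the best-precedented asymmetric step among the three plans. It also solves C4 by catalyst control, where the chosen plan relies on the substrate. In key-step risk this road is ahead.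
- Weak points: only one stereocentre is set and ring B remains an anisole. C5, C10 and C9 would all have to be created during or after dearomatisation (dissolving-metal reduction beside a prenyl alkene, introduction of the C10 methyl, control of the cis fusion next to C4). That lengthens the route.
- Comparison: the chosen plan accepts a less proven key step because that step delivers the bicyclic core with both fusion centres, after which C4, C3 and C9 follow one rule (attack on the convex face).

Key step: step 9

**Conventions and assumptions**
- Numbering and faces: the decalin carbons keep the numbers C1–C10 of 35 in every intermediate, C11 is the methylene between C9 and the pyranone, and α is the face carrying H5 and the C10 methyl.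
- Ligand sense: (R)-BINAP is written in step 9; which antipode of the ligand leads to 14 and not to its mirror image has to be found by experiment, and that antipode is the one meant.
- Mixtures: 16 (C4), 28 and 29 (C9, C11) and 30 (alkene geometry) are carried on as mixtures, because these elements are erased or reset in the following step.

## Route

Step 1
Reactants: 1 2-methylpent-4-enal (racemic); 2 methyl vinyl ketone
Product: 4 4-allyl-4-methylcyclohex-2-en-1-one (racemic), via Michael adduct 3 (not isolated)
Conditions: H2SO4 (cat.), PhH, 45 °C, then reflux (Dean–Stark)
Reagents that add atoms: none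
Why: Acid-catalysed Michael addition of the aldehyde enol to the enone followed by intramolecular aldol condensation (Robinson-type annulation of an α,α-disubstituted aldehyde) gives the 4,4-disubstituted cyclohexenone; the quaternary carbon (later C10) is racemic here, which is harmless because step 2 makes it achiral.

Step 2
Reactants: 4 4-allyl-4-methylcyclohex-2-en-1-one
Product: 5 4-allyl-4-methylcyclohexa-2,5-dien-1-one
Conditions: DDQ, dioxane, reflux
Reagents that add atoms: none
Why: Quinone dehydrogenation of a 4,4-disubstituted cyclohexenone to the cross-conjugated dienone is a standard reaction; the quaternary carbon prevents aromatisation and the product has a mirror plane.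

Step 3
Reactants: 5 4-allyl-4-methylcyclohexa-2,5-dien-1-one
Product: 7 2-(1-methyl-4-oxocyclohexa-2,5-dien-1-yl)acetaldehyde, via ozonide 6 (not isolated)
Conditions: O3, CH2Cl2, −78 °C (stopped when 5 is consumed); then PPh3, −78 °C → rt
Reagents that add atoms: ozone, [O-][O+]=O
Why: Ozonolysis with reductive work-up; electrophilic ozone cleaves the terminal alkene much faster than the electron-poor dienone double bonds, and the anhydrous conditions avoid hydrate formation and oxa-Michael closure onto the dienone.

Step 4
Reactants: 7 2-(1-methyl-4-oxocyclohexa-2,5-dien-1-yl)acetaldehyde; 8 ethynylmagnesium bromide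
Product: 9 4-(2-hydroxybut-3-yn-1-yl)-4-methylcyclohexa-2,5-dien-1-one (racemic)
Conditions: THF, −78 °C; sat. aq. NH4Cl at −78 °C
Reagents that add atoms: none
Why: Grignard 1,2-addition; the aldehyde is far more electrophilic than the vinylogously stabilised dienone carbonyl, and the cold quench keeps the alkoxide from adding to the dienone.

Step 5
Reactants: 9 4-(2-hydroxybut-3-yn-1-yl)-4-methylcyclohexa-2,5-dien-1-one
Product: 10 4-methyl-4-(2-oxobut-3-yn-1-yl)cyclohexa-2,5-dien-1-one
Conditions: Dess–Martin periodinane, NaHCO3, CH2Cl2, 0 °C → rt
Reagents that add atoms: none
Why: Dess–Martin oxidation of a propargylic alcohol to the ynone under buffered, near-neutral conditions; the carbinol centre is removed.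

Step 6
Reactants: 10 4-methyl-4-(2-oxobut-3-yn-1-yl)cyclohexa-2,5-dien-1-one
Product: 11 4-[(2-ethynyl-1,3-dioxolan-2-yl)methyl]-4-methylcyclohexa-2,5-dien-1-one
Conditions: (TMSOCH2)2, TMSOTf (cat.), CH2Cl2, −78 → −20 °C
Reagents that add atoms: 1,2-bis(trimethylsilyloxy)ethane, C[Si](C)(C)OCCO[Si](C)(C)C
Why: Noyori ketalisation; the ynone carbonyl is ketalised while the cross-conjugated cyclohexadienone carbonyl is known to resist ketalisation (as in steroidal 1,4-dien-3-ones), and the aprotic low-temperature conditions avoid dienone–phenol rearrangement.

Step 7
Reactants: 11 4-[(2-ethynyl-1,3-dioxolan-2-yl)methyl]-4-methylcyclohexa-2,5-dien-1-one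
Product: 12 4-{[2-(bromoethynyl)-1,3-dioxolan-2-yl]methyl}-4-methylcyclohexa-2,5-dien-1-one
Conditions: NBS, AgNO3 (cat.), acetone, rt
Reagents that add atoms: N-bromosuccinimide, O=C1CCC(=O)N1Br
Why: Silver-catalysed electrophilic bromination of a terminal alkyne is specific for the acetylenic C–H and leaves ketal and dienone untouched.

Step 8
Reactants: 12 4-{[2-(bromoethynyl)-1,3-dioxolan-2-yl]methyl}-4-methylcyclohexa-2,5-dien-1-one
Product: 13 4-{[2-((Z)-2-bromoethenyl)-1,3-dioxolan-2-yl]methyl}-4-methylcyclohexa-2,5-dien-1-one
Conditions: 2-nitrobenzenesulfonylhydrazide, Et3N, THF/iPrOH, rt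
Reagents that add atoms: none
Why: Diimide reduction transfers two hydrogens to one face of the bromoalkyne, the standard way to (Z)-1-haloalkenes; the carbonyl is not reduced and the linear bromoalkyne should react ahead of the hindered cis-disubstituted dienone alkenes.

Step 9
Reactants: 13 4-{[2-((Z)-2-bromoethenyl)-1,3-dioxolan-2-yl]methyl}-4-methylcyclohexa-2,5-dien-1-one
Product: 14 cis-fused enone ketal (ring A: C1=C2–C3(=O) enone with C4H2; ring B: C6=C7 alkene; C8 as 1,3-dioxolane; H5 and C10 methyl both α)
Conditions: Pd(OAc)2 (5 mol%), (R)-BINAP (7.5 mol%), HCO2Na (2 equiv), DMF, 60 °C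
Reagents that add atoms: none
Why: Proposed new method: enantioselective desymmetrising reductive Heck cyclisations of cyclohexadienones are established for aryl halide tethers and racemic reductive Heck cyclisations of alkenyl halides onto cyclic enones are established, but the enantioselective closure with an alkenyl bromide on an all-carbon tether is assumed here by combining the two. Zerovalent palladium–BINAP inserts into the C6–Br bond with retention of the (Z) geometry, the divalent alkenylpalladium adds syn across one of the two enantiotopic C4=C5 bonds, and the resulting palladium enolate, whose only β-hydrogen (H5) is anti to the metal, cannot eliminate and is reduced by formate (anion exchange, loss of CO2, C–H reductive elimination at C4). Ring B closes in the 6-exo-trig mode, C6 bonding to C5 while palladium goes to C4 outside the new ring. The fusion is cis by geometry: the four-atom tether starts at C10 and can reach C5 only on its own face, so H5 and the C10 methyl end up on the same face. The absolute configuration of C5 and C10, which are created together, is decided by the chiral ligand when it selects one of the two enantiotopic alkenes in the insertion step. The selectivities needed are this enantiotopic-group selection and cyclisation ahead of direct formate reduction of the alkenylpalladium; the second is helped by the two fully substituted tether carbons (C10 and the ketal carbon C8), the low solubility of HCO2Na and the polarity match between an electron-neutral alkenylpalladium and an electron-poor enone. The ketal keeps the (Z)-bromide configurationally stable, which a β-bromoenone exposed to bromide and formate would not be.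

Step 10
Reactants: 14 cis-fused enone ketal; 15 prenyl bromide (1-bromo-3-methylbut-2-ene)
Product: 16 C4-prenyl enone ketal (C4 epimers)
Conditions: LiN(iPr)2, THF, −78 °C; then 15, −78 → −20 °C
Reagents that add atoms: none
Why: Kinetic α′-deprotonation of the cyclohexenone at C4 (the only acidic CH2, since C8 is a ketal and C10 is quaternary) and SN2 alkylation of the cross-conjugated lithium enolate by an allylic bromide; the C4 configuration formed here is erased in step 11.

Step 11
Reactants: 16 C4-prenyl enone ketal
Product: 17 4α-methyl-4β-prenyl enone ketal (C4 quaternary; C1=C2–C3(=O) retained)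
Conditions: LiN(iPr)2, THF/DMPU, −78 °C; MeI, −78 → 0 °C
Reagents that add atoms: iodomethane, CI
Why: Second enolate alkylation; the planar C3–C4 enolate is attacked by methyl iodide on the convex α face, anti to the C5–C6 bond and away from ring B, so the methyl becomes α and the prenyl group installed first is turned to the β face, which sets C4.

Step 12
Reactants: 17 4α-methyl-4β-prenyl enone ketal
Product: 18 4α-methyl-4β-prenyl C3 ketone ketal (C1–C2 saturated)
Conditions: [(Ph3P)CuH]6, PhH, H2O, rt
Reagents that add atoms: none
Why: Copper hydride conjugate reduction is specific for the enone C=C and leaves the isolated C6=C7 and prenyl alkenes and the ketal untouched.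

Step 13
Reactants: 18 4α-methyl-4β-prenyl C3 ketone ketal
Product: 19 3β-alcohol (4α-methyl; 4β-prenyl; C8 ketal)
Conditions: NaBH4, MeOH, 0 °C
Reagents that add atoms: none
Why: Hydride reduction of the only carbonyl; attack on the convex α face (the β face is screened by the C4 prenyl group and by ring B) should give the 3β-alcohol, cis to the C4 chain.

Step 14
Reactants: 19 3β-alcohol
Product: 20 3β-tert-butyldimethylsilyl ether (C8 ketal)
Conditions: TBSOTf, 2,6-lutidine, CH2Cl2, −78 → 0 °C
Reagents that add atoms: tert-butyldimethylsilyl trifluoromethanesulfonate, CC(C)(C)[Si](C)(C)OS(=O)(=O)C(F)(F)F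
Why: Silylation of a hindered secondary alcohol with a silyl triflate; the lutidine buffer keeps the ketal intact.

Step 15
Reactants: 20 3β-tert-butyldimethylsilyl ether
Product: 21 ring B enone (C6=C7–C8(=O) with C9H2; 3β-OTBS; 4α-methyl; 4β-prenyl)
Conditions: TsOH·H2O (cat.), THF/H2O, rt
Reagents that add atoms: water, O
Why: Acid-catalysed hydrolysis of an allylic ketal is fast (allyl-stabilised oxocarbenium ion) and unveils the C8 ketone as an enone whose only α-hydrogens are at C9; the hindered TBS ether and the prenyl group tolerate the mild acid.

Step 16
Reactants: 22 methyl acetoacetate; 23 malonyl dichloride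
Product: 24 methyl 4-hydroxy-2-methyl-6-oxo-6H-pyran-3-carboxylate
Conditions: CH2Cl2, rt → 40 °C (HCl evolved)
Reagents that add atoms: none
Why: Malonyl dichloride acylates the β-keto ester twice (C-acylation at the active methylene, O-acylation of the ketone enol), the established condensation that gives 4-hydroxy-2-pyranones carrying the ester at the position next to the methyl.

Step 17
Reactants: 24 methyl 4-hydroxy-2-methyl-6-oxo-6H-pyran-3-carboxylate
Product: 25 methyl 5-bromo-4-hydroxy-2-methyl-6-oxo-6H-pyran-3-carboxylate
Conditions: NBS, MeCN, rt (dark)
Reagents that add atoms: N-bromosuccinimide, O=C1CCC(=O)N1Br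
Why: Electrophilic bromination at the enolic carbon between the hydroxyl-bearing carbon and the lactone carbonyl, the most nucleophilic position of a 4-hydroxy-2-pyranone.

Step 18
Reactants: 25 methyl 5-bromo-4-hydroxy-2-methyl-6-oxo-6H-pyran-3-carboxylate
Product: 26 methyl 5-bromo-6-methoxy-2-methyl-4-oxo-4H-pyran-3-carboxylate
Conditions: MeOTf, CH2Cl2, rt; then aq. NaHCO3
Reagents that add atoms: methyl trifluoromethanesulfonate, COS(=O)(=O)C(F)(F)F
Why: A hard methylating agent alkylates the neutral 4-hydroxy-2-pyranone at its most basic oxygen, the lactone carbonyl, and loss of the hydroxyl proton gives the 2-methoxy-4-pyranone; this is the known route to α-methoxy-γ-pyranones, whereas methylation of the anion would give the isomeric 4-methoxy-2-pyranone.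

Step 19
Reactants: 26 methyl 5-bromo-6-methoxy-2-methyl-4-oxo-4H-pyran-3-carboxylate
Product: 27 methyl 5-formyl-6-methoxy-2-methyl-4-oxo-4H-pyran-3-carboxylate
Conditions: Pd(PPh3)4 (cat.), CO (3 atm), Bu3SnH (slow addition), PhMe, 50 °C
Reagents that add atoms: carbon monoxide, [C-]#[O+]
Why: Palladium-catalysed formylation of a vinyl bromide with CO and a tin hydride (Stille formylation): oxidative addition at the α-bromoenone carbon, CO insertion and hydride transfer to the acylpalladium.

Step 20
Reactants: 21 ring B enone; 27 methyl 5-formyl-6-methoxy-2-methyl-4-oxo-4H-pyran-3-carboxylate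
Product: 30 C9=C11 pyranylmethylidene dienone (3β-OTBS; 4α-methyl; 4β-prenyl; alkene geometry not defined), via lithium aldolate 28 (not isolated), via C11 mesylate 29 (not isolated)
Conditions: LiN(iPr)2, THF, −78 °C; 27; MsCl, −78 → 0 °C; DBU, 0 °C → rt
Reagents that add atoms: none
Why: Aldol condensation: the kinetic α′-lithium enolate (C9 is the only α-CH2 and ring A has no carbonyl) adds to the non-enolisable aldehyde, and the mesylated aldolate eliminates by E1cB towards C11, the only direction open because C10 is quaternary.

Step 21
Reactants: 30 C9=C11 pyranylmethylidene dienone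
Product: 31 C8 ketone with 9β-pyranylmethyl group (H9 α; ring B saturated; 3β-OTBS; 4α-methyl; 4β-prenyl)
Conditions: [(Ph3P)CuH]6, PhH, H2O, rt
Reagents that add atoms: none
Why: Copper hydride conjugate reduction of both arms of the cross-conjugated dienone (hydride to C11 and to C6) without touching the prenyl alkene or the pyranone; the C8–C9 enolate is protonated kinetically on the convex α face, which places H9 α and C11 β and so sets C9.

Step 22
Reactants: 31 C8 ketone with 9β-pyranylmethyl group
Product: 32 tertiary alcohol (C4 chain CH2CH2C(CH3)2OH; C8 ketone; 3β-OTBS)
Conditions: Co(acac)2 (cat.), PhSiH3, O2 (1 atm), THF/iPrOH, rt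
Reagents that add atoms: dioxygen, O=O
Why: Mukaiyama hydration: hydrogen-atom transfer from a cobalt hydride to the trisubstituted alkene gives the tertiary radical, which is trapped by oxygen and reduced by the silane to the Markovnikov alcohol; the prenyl group is the only unactivated alkene left.

Step 23
Reactants: 32 tertiary alcohol
Product: 33 C8 exocyclic methylene compound (tertiary alcohol; 3β-OTBS)
Conditions: Zn, CH2Br2, TiCl4, THF/CH2Cl2, 0 °C → rt
Reagents that add atoms: dibromomethane, BrCBr
Why: Takai–Lombardo methylenation is non-basic, so the C9 centre next to the ketone is not epimerised, and it is selective for ketones over the ester and the pyranone carbonyl.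

Step 24
Reactants: 33 C8 exocyclic methylene compound
Product: 34 tertiary formate (3β-OTBS)
Conditions: acetic formic anhydride, pyridine, DMAP (cat.), CH2Cl2, 0 °C → rt
Reagents that add atoms: acetic formic anhydride, CC(=O)OC=O
Why: Acyl transfer from the mixed anhydride occurs at the more electrophilic formyl carbon and formylates the tertiary alcohol; the secondary hydroxyl is blocked as its silyl ether.

Step 25
Reactants: 34 tertiary formate
Product: 35 CNP0292250.1
Conditions: HF·pyridine, pyridine/THF, 0 °C → rt
Reagents that add atoms: none
Why: Fluoride-mediated silyl ether cleavage under mildly acidic conditions, which the formate, the exocyclic alkene and the pyranone tolerate; no stereocentre is touched.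

## Compound list

1 | 2-methylpent-4-enal (racemic) | C=CCC(C)C=O | starting material
2 | methyl vinyl ketone (but-3-en-2-one) | CC(=O)C=C | starting material
3 | 2-allyl-2-methyl-5-oxohexanal (racemic Michael adduct) | CC(=O)CCC(C)(CC=C)C=O | intermediate
4 | 4-allyl-4-methylcyclohex-2-en-1-one (racemic) | O=C1C=CC(C)(CC=C)CC1 | intermediate
5 | 4-allyl-4-methylcyclohexa-2,5-dien-1-one | O=C1C=CC(C)(CC=C)C=C1 | intermediate
6 | 4-methyl-4-[(1,2,4-trioxolan-3-yl)methyl]cyclohexa-2,5-dien-1-one (ozonide) | O=C1C=CC(C)(CC2OCOO2)C=C1 | intermediate
7 | 2-(1-methyl-4-oxocyclohexa-2,5-dien-1-yl)acetaldehyde | O=CCC1(C)C=CC(=O)C=C1 | intermediate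
8 | ethynylmagnesium bromide | C#C[Mg]Br | starting material
9 | 4-(2-hydroxybut-3-yn-1-yl)-4-methylcyclohexa-2,5-dien-1-one (racemic) | C#CC(O)CC1(C)C=CC(=O)C=C1 | intermediate
10 | 4-methyl-4-(2-oxobut-3-yn-1-yl)cyclohexa-2,5-dien-1-one | C#CC(=O)CC1(C)C=CC(=O)C=C1 | intermediate
11 | 4-[(2-ethynyl-1,3-dioxolan-2-yl)methyl]-4-methylcyclohexa-2,5-dien-1-one | C#CC1(OCCO1)CC2(C)C=CC(=O)C=C2 | intermediate
12 | 4-{[2-(bromoethynyl)-1,3-dioxolan-2-yl]methyl}-4-methylcyclohexa-2,5-dien-1-one | BrC#CC1(OCCO1)CC2(C)C=CC(=O)C=C2 | intermediate
13 | 4-{[2-((Z)-2-bromoethenyl)-1,3-dioxolan-2-yl]methyl}-4-methylcyclohexa-2,5-dien-1-one | O=C1C=CC(C)(CC2(OCCO2)/C=C\Br)C=C1 | intermediate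
14 | cis-fused enone ketal: C1=C2–C3(=O) enone, C4H2, H5 α, C6=C7 alkene, C8 spiro-1,3-dioxolane, C9H2, C10 methyl α | C12(OCCO1)C=C[C@H]3CC(=O)C=C[C@@]3(C)C2 | intermediate
15 | prenyl bromide (1-bromo-3-methylbut-2-ene) | CC(C)=CCBr | starting material
16 | 14 with a prenyl group at C4 (both C4 epimers) | C12(OCCO1)C=C[C@H]3C(CC=C(C)C)C(=O)C=C[C@@]3(C)C2 | intermediate
17 | 4α-methyl-4β-prenyl enone ketal (C1=C2–C3(=O); C8 dioxolane) | C12(OCCO1)C=C[C@H]3[C@@](C)(CC=C(C)C)C(=O)C=C[C@@]3(C)C2 | intermediate
18 | 4α-methyl-4β-prenyl C3 ketone (C1–C2 saturated; C6=C7; C8 dioxolane) | C12(OCCO1)C=C[C@H]3[C@@](C)(CC=C(C)C)C(=O)CC[C@@]3(C)C2 | intermediate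
19 | 3β-alcohol of 18 | C12(OCCO1)C=C[C@H]3[C@@](C)(CC=C(C)C)[C@@H](O)CC[C@@]3(C)C2 | intermediate
20 | 3β-TBS ether of 19 | C12(OCCO1)C=C[C@H]3[C@@](C)(CC=C(C)C)[C@@H](O[Si](C)(C)C(C)(C)C)CC[C@@]3(C)C2 | intermediate
21 | ring B enone: C6=C7–C8(=O), C9H2; 3β-OTBS; 4α-methyl, 4β-prenyl; H5 and C10 methyl α | O=C1C=C[C@H]2[C@@](C)(CC=C(C)C)[C@@H](O[Si](C)(C)C(C)(C)C)CC[C@@]2(C)C1 | intermediate
22 | methyl acetoacetate | CC(=O)CC(=O)OC | starting material
23 | malonyl dichloride | O=C(Cl)CC(=O)Cl | starting material
24 | methyl 4-hydroxy-2-methyl-6-oxo-6H-pyran-3-carboxylate | COC(=O)C1=C(C)OC(=O)C=C1O | intermediate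
25 | methyl 5-bromo-4-hydroxy-2-methyl-6-oxo-6H-pyran-3-carboxylate | COC(=O)C1=C(C)OC(=O)C(Br)=C1O | intermediate
26 | methyl 5-bromo-6-methoxy-2-methyl-4-oxo-4H-pyran-3-carboxylate | COC(=O)c1c(C)oc(OC)c(Br)c1=O | intermediate
27 | methyl 5-formyl-6-methoxy-2-methyl-4-oxo-4H-pyran-3-carboxylate | COC(=O)c1c(C)oc(OC)c(C=O)c1=O | intermediate
28 | lithium aldolate of 21 and 27 (C9 and C11 not defined) | O=C1C=C[C@H]2[C@@](C)(CC=C(C)C)[C@@H](O[Si](C)(C)C(C)(C)C)CC[C@@]2(C)C1C(O[Li])c1c(OC)oc(C)c(C(=O)OC)c1=O | intermediate
29 | C11 methanesulfonate of the aldol (C9 and C11 not defined) | O=C1C=C[C@H]2[C@@](C)(CC=C(C)C)[C@@H](O[Si](C)(C)C(C)(C)C)CC[C@@]2(C)C1C(OS(C)(=O)=O)c1c(OC)oc(C)c(C(=O)OC)c1=O | intermediate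
30 | C9=C11 pyranylmethylidene dienone (alkene geometry not defined) | O=C1C=C[C@H]2[C@@](C)(CC=C(C)C)[C@@H](O[Si](C)(C)C(C)(C)C)CC[C@@]2(C)C1=Cc1c(OC)oc(C)c(C(=O)OC)c1=O | intermediate
31 | C8 ketone, 9β-pyranylmethyl (H9 α), 3β-OTBS, 4α-methyl, 4β-prenyl | O=C1CC[C@H]2[C@@](C)(CC=C(C)C)[C@@H](O[Si](C)(C)C(C)(C)C)CC[C@@]2(C)[C@H]1Cc1c(OC)oc(C)c(C(=O)OC)c1=O | intermediate
32 | 31 with the C4 chain hydrated to CH2CH2C(CH3)2OH | O=C1CC[C@H]2[C@@](C)(CCC(C)(C)O)[C@@H](O[Si](C)(C)C(C)(C)C)CC[C@@]2(C)[C@H]1Cc1c(OC)oc(C)c(C(=O)OC)c1=O | intermediate
33 | 32 with C8 as exocyclic methylene | C=C1CC[C@H]2[C@@](C)(CCC(C)(C)O)[C@@H](O[Si](C)(C)C(C)(C)C)CC[C@@]2(C)[C@H]1Cc1c(OC)oc(C)c(C(=O)OC)c1=O | intermediate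
34 | tertiary formate of 33 (3β-OTBS) | C=C1CC[C@H]2[C@@](C)(CCC(C)(C)OC=O)[C@@H](O[Si](C)(C)C(C)(C)C)CC[C@@]2(C)[C@H]1Cc1c(OC)oc(C)c(C(=O)OC)c1=O | intermediate
35 | CNP0292250.1 | C=C1CC[C@H]2[C@@](C)(CCC(C)(C)OC=O)[C@@H](O)CC[C@@]2(C)[C@H]1Cc1c(OC)oc(C)c(C(=O)OC)c1=O | target

## Step count and least certain steps

Total: 25 steps. Longest linear sequence: 21 steps (steps 1–15 and 20–25). Steps 16–19 are a four-step side branch to aldehyde 27.

**Step 9 (key step).** Two things are most likely to go wrong. The alkenylpalladium may be reduced by formate before it inserts. The ligand may discriminate poorly between the two enantiotopic alkenes, because the quaternary carbon lies far from the metal during insertion. Fallback by known chemistry: starting from 13, cyclise with the achiral catalyst Pd(PPh3)4 and HCO2Na in DMF (reductive Heck cyclisation of an alkenyl halide onto a cyclic enone) to the racemic cis-fused enone ketal F1. Then separate the enantiomers by preparative chromatography on a chiral stationary phase. The matching enantiomer is 14, where the route is rejoined.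

**Step 8.** Over-reduction is the danger: diimide may also saturate the dienone double bonds, or reduce the bromoalkene further, before the bromoalkyne is consumed. Fallback: set the bromide geometry by ionic anti-hydrobromination instead of hydrogen transfer. Starting from ynone 10, LiBr and AcOH in MeCN give the (Z)-β-bromoenone, 4-[(Z)-4-bromo-2-oxobut-3-enyl]-4-methylcyclohexa-2,5-dien-1-one F2. Low-temperature ketalisation of F2 as in step 6 returns to 13. The ketalisation of F2 carries its own risk of attack at the bromine-bearing carbon.

**Step 13.** Poor facial selectivity of hydride delivery would give the 3α-alcohol. Fallback: replace substrate control by reagent control. Starting from 18, reduce with a Corey–Bakshi–Shibata oxazaborolidine and catecholborane at −78 °C, choosing the catalyst antipode that delivers hydride to the α face. The quaternary C4 and the C2 methylene are well differentiated as large and small groups. This returns to 19 and makes no new compound (F0).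

**Step 20.** The hindered aldolate may revert (retro-aldol) on warming. The elimination next to the quaternary C10 may be slow. Proton transfer from the acidic pyranone methyl may quench the enolate. Fallback: build C11 first and attach the pyranone by cross-coupling. Starting from 21, α-methylenation with paraformaldehyde and N-methylanilinium trifluoroacetate gives the C9 exo-methylene dienone F3. A Heck reaction of F3 with bromide 26 (Pd(OAc)2, P(o-tol)3, NaHCO3, Bu4NCl, DMF, 80 °C) then gives 30. β-Hydride elimination can only occur towards C11, so the alkylidene is the only possible product.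

**Step 21.** Protonation of the enolate on the concave face, or later epimerisation at C9 while C8 is still a ketone, would give the 9α-epimer. The hindered C9=C11 bond may also be reduced incompletely.

## Further compounds

F1 | step 9 | racemic cis-fused enone ketal (14 and its enantiomer) | C12(OCCO1)C=C[C@H]3CC(=O)C=C[C@@]3(C)C2.C12(OCCO1)C=C[C@@H]3CC(=O)C=C[C@]3(C)C2
F2 | step 8 | 4-[(Z)-4-bromo-2-oxobut-3-enyl]-4-methylcyclohexa-2,5-dien-1-one | O=C1C=CC(C)(CC(=O)/C=C\Br)C=C1
F0 | step 13 | none | none
F3 | step 20 | C9 exo-methylene dienone (C6=C7–C8(=O)–C9=CH2; 3β-OTBS; 4α-methyl, 4β-prenyl) | O=C1C=C[C@H]2[C@@](C)(CC=C(C)C)[C@@H](O[Si](C)(C)C(C)(C)C)CC[C@@]2(C)C1=C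
A1 | alternative 1 | acyclic trienoate: (Z)-2-methylenoate, C8 dioxolane, C9 CH2OPMB, 1-silyloxy diene | COC(=O)/C(C)=C\CCC1(OCCO1)[C@H](COCc1ccc(OC)cc1)/C(C)=C/C=C/O[Si](C)(C)C(C)(C)C
A2 | alternative 1 | cis-fused octalin (C3 silyl ether, C4 methyl and ester, C10 methyl, C8 dioxolane, C9 CH2OPMB) | O1CCOC12CC[C@H]3[C@@](C)(C(=O)OC)[C@@H](O[Si](C)(C)C(C)(C)C)C=C[C@@]3(C)[C@H]2COCc4ccc(OC)cc4
A3 | alternative 2 | 1-(2-bromo-5-methoxyphenyl)-4,7-dimethyloct-6-en-3-one (racemic) | CC(CC=C(C)C)C(=O)CCc1cc(OC)ccc1Br
A4 | alternative 2 | 6-methoxy-1-methyl-1-prenyl-2-tetralone | O=C1CCc2cc(OC)ccc2[C@@]1(C)CC=C(C)C
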